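**Retrosynthetic overview**
- The target is the 7-O-prenyl ether of limocitrin (flavone numbering: O1, C2–C4 in ring C, C4a–C8a in ring A, primed positions in ring B). The prenyl group goes on last, at O7, after the O7 acetate of the peracetylated tetraol has been removed selectively.
- Ring C is opened at C4–C4a, leading back to (E)-2-(benzyloxy)-3-aryl-3-aryloxyacrylic acid, whose carboxyl group acylates ring A in an intramolecular Friedel–Crafts reaction.
- The strategy rests on ring A: of its two carbons ortho to O1, C8 already carries the methoxy group, so C4a is the only position where ring C can close.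
- The acid comes from the enol tosylate of an α-benzyloxy-β-keto ester (Claisen acylation of ethyl benzyloxyacetate with O-benzylvanilloyl chloride) and 3,5-bis(benzyloxy)-2-methoxyphenol. The phenol comes from 2,4,6-trihydroxybenzaldehyde by dibenzylation, MOM protection, Baeyer–Villiger oxidation, O-methylation and MOM removal.
- Rings A and B are carried in by the building blocks; ring C is the only ring formed (step 11).

Key step: step 11

Assumption: 4-(benzyloxy)-3-methoxybenzoic acid is taken as a catalogue compound, and the enol tosylate and aryloxyacrylates are drawn as the isomers expected from the chelated lithium enolate and retentive substitution; their geometric purity is not critical because the alkene can equilibrate in step 11.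

**Route**

Step 1
Reactants: 1 2,4,6-trihydroxybenzaldehyde
Product: 2 2,4-bis(benzyloxy)-6-hydroxybenzaldehyde
Conditions: BnBr (2.05 equiv), K2CO3 (2.1 equiv), DMF, 0 °C to rt
Reagents that add atoms: benzyl bromide, BrCc1ccccc1
Why: Williamson etherification alkylates the 4-OH and one ortho-OH, while the last ortho-OH is hydrogen-bonded to the formyl oxygen and should react slowest.

Step 2
Reactants: 2 2,4-bis(benzyloxy)-6-hydroxybenzaldehyde
Product: 3 2,4-bis(benzyloxy)-6-(methoxymethoxy)benzaldehyde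
Conditions: MOMCl, K2CO3, acetone, 50 °C
Reagents that add atoms: chloromethyl methyl ether, COCCl
Why: Williamson-type alkylation caps the chelated phenol as an acetal that should survive peracid and base and come off later without touching benzyl ethers.

Step 3
Reactants: 3 2,4-bis(benzyloxy)-6-(methoxymethoxy)benzaldehyde
Product: 5 2,4-bis(benzyloxy)-6-(methoxymethoxy)phenol, via aryl formate 4 (not isolated)
Conditions: mCPBA, CH2Cl2, 0 °C to rt; then K2CO3 (cat.), MeOH, rt
Reagents that add atoms: 3-chloroperoxybenzoic acid, OOC(=O)c1cccc(Cl)c1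
Why: In this Baeyer–Villiger (Dakin-type) oxidation the electron-rich trialkoxyaryl group migrates to give the aryl formate, which carbonate-catalysed methanolysis should cleave to the phenol.

Step 4
Reactants: 5 2,4-bis(benzyloxy)-6-(methoxymethoxy)phenol
Product: 6 1,5-bis(benzyloxy)-2-methoxy-3-(methoxymethoxy)benzene
Conditions: MeI, K2CO3, DMF, rt
Reagents that add atoms: iodomethane, CI
Why: Williamson methylation of the only free phenol fixes the future 8-methoxy group.

Step 5
Reactants: 6 1,5-bis(benzyloxy)-2-methoxy-3-(methoxymethoxy)benzene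
Product: 7 3,5-bis(benzyloxy)-2-methoxyphenol
Conditions: HCl (cat.), MeOH, 40 °C
Reagents that add atoms: none
Why: Acid-catalysed acetal exchange with methanol removes the MOM group, and benzyl and methyl aryl ethers are stable to dilute methanolic HCl.

Step 6
Reactants: 8 4-(benzyloxy)-3-methoxybenzoic acid
Product: 9 4-(benzyloxy)-3-methoxybenzoyl chloride
Conditions: (COCl)2, DMF (cat.), CH2Cl2, 0 °C to rt
Reagents that add atoms: oxalyl chloride, ClC(=O)C(=O)Cl
Why: Acid chloride formation through the Vilsmeier-type chloroiminium catalyst leaves the benzyl ether untouched.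

Step 7
Reactants: 9 4-(benzyloxy)-3-methoxybenzoyl chloride; 10 ethyl 2-(benzyloxy)acetate
Product: 11 ethyl 2-(benzyloxy)-3-[4-(benzyloxy)-3-methoxyphenyl]-3-oxopropanoate (racemic)
Conditions: 10 (2.2 equiv), LiN(SiMe3)2 (2.2 equiv), THF, −78 °C; then 9, −78 to −40 °C; aq. NH4Cl
Reagents that add atoms: none
Why: In this crossed Claisen acylation the lithium ester enolate attacks the non-enolisable aroyl chloride, and the second equivalent of enolate deprotonates the more acidic keto ester, which should prevent double acylation.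

Step 8
Reactants: 11 ethyl 2-(benzyloxy)-3-[4-(benzyloxy)-3-methoxyphenyl]-3-oxopropanoate
Product: 12 ethyl (2E)-2-(benzyloxy)-3-[4-(benzyloxy)-3-methoxyphenyl]-3-{[(4-methylphenyl)sulfonyl]oxy}prop-2-enoate
Conditions: LiN(SiMe3)2, THF, −78 °C; then Ts2O, −78 °C to rt
Reagents that add atoms: 4-methylbenzenesulfonic anhydride, Cc1ccc(cc1)S(=O)(=O)OS(=O)(=O)c1ccc(C)cc1
Why: O-sulfonylation of the chelated lithium enolate with the anhydride, which cannot chlorinate carbon, should place the tosyloxy group cis to the ester.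

Step 9
Reactants: 12 enol tosylate; 7 3,5-bis(benzyloxy)-2-methoxyphenol
Product: 13 ethyl (2E)-2-(benzyloxy)-3-[4-(benzyloxy)-3-methoxyphenyl]-3-[3,5-bis(benzyloxy)-2-methoxyphenoxy]prop-2-enoate
Conditions: Cs2CO3, DMF, 60 °C
Reagents that add atoms: none
Why: In this nucleophilic vinylic substitution (addition–elimination) the cesium phenoxide adds to the β-carbon of the acrylate and the ester enolate expels tosylate, with retention expected so that the aryloxy group ends cis to the ester.

Step 10
Reactants: 13 ethyl (2E)-3-aryloxy-2-(benzyloxy)-3-arylprop-2-enoate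
Product: 14 (2E)-2-(benzyloxy)-3-[4-(benzyloxy)-3-methoxyphenyl]-3-[3,5-bis(benzyloxy)-2-methoxyphenoxy]prop-2-enoic acid
Conditions: LiOH, THF/MeOH/H2O, 45 °C; then 1 M HCl, 0 °C
Reagents that add atoms: lithium hydroxide (its oxygen becomes the carboxyl OH), [Li+].[OH-]
Why: Saponification of the ethyl ester should win over conjugate attack because the tetrasubstituted, donor-substituted β-carbon is shielded, and cold acidification avoids enol-ether hydrolysis.

Step 11
Reactants: 14 (2E)-2-(benzyloxy)-3-[4-(benzyloxy)-3-methoxyphenyl]-3-[3,5-bis(benzyloxy)-2-methoxyphenoxy]prop-2-enoic acid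
Product: 16 3,5,7-tris(benzyloxy)-2-[4-(benzyloxy)-3-methoxyphenyl]-8-methoxy-4H-chromen-4-one, via trifluoroacetic mixed anhydride 15 (not isolated)
Conditions: (CF3CO)2O (2 equiv), CH2Cl2, 0 °C to rt
Reagents that add atoms: trifluoroacetic anhydride, O=C(OC(=O)C(F)(F)F)C(F)(F)F (its acyl group is held only in 15 and leaves again as trifluoroacetic acid; no atom of it stays in 16)
Why: The anhydride turns the carboxyl group into mixed anhydride 15, whose acyl carbon (as such or as the derived acylium ion) is attacked by C6 of the phenoxy ring, the future C4a, and loss of a proton rearomatises ring A to give the 4-pyranone. This is an intramolecular Friedel–Crafts acylation, the acid-mediated cycloacylation of 3-aryloxyacrylic acids to chromones and flavones, and mild anhydride activation should suffice because the attacking carbon is ortho to the ether oxygen, ortho to one benzyloxy group and para to the other. Ring C closes in a 6-exo-trig mode at the acyl carbon, forming C4–C4a, with O1–C2 and the C3 oxygen already in place. No stereocentre is formed. The step needs attack at C4a and not at C8, which is secured because C8 carries the methoxy group, and it needs the carboxyl cis to the aryloxy group, which 14 has and which rotation in the acylium ion (ketene–oxocarbenium form) or reversible protonation at C3 should restore for any other isomer. Closure onto ring B to an indenone is disfavoured by the five-membered ring and by the much lower nucleophilicity of ring B.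

Step 12
Reactants: 16 3,5,7-tris(benzyloxy)-2-[4-(benzyloxy)-3-methoxyphenyl]-8-methoxy-4H-chromen-4-one
Product: 17 3,5,7-trihydroxy-2-(4-hydroxy-3-methoxyphenyl)-8-methoxy-4H-chromen-4-one (limocitrin)
Conditions: H2 (1 atm), 10% Pd/C, THF/MeOH, rt
Reagents that add atoms: none
Why: Hydrogenolysis cleaves the four benzyl ethers, while the C2=C3 bond, part of the vinylogous ester, should not be reduced at 1 atm.

Step 13
Reactants: 17 limocitrin
Product: 18 2-[4-(acetyloxy)-3-methoxyphenyl]-8-methoxy-4-oxo-4H-chromene-3,5,7-triyl triacetate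
Conditions: Ac2O, pyridine, DMAP (cat.), rt
Reagents that add atoms: acetic anhydride, CC(=O)OC(C)=O
Why: Exhaustive O-acylation, with DMAP catalysis for the two hydroxyls hydrogen-bonded to the C4 carbonyl.

Step 14
Reactants: 18 limocitrin tetraacetate
Product: 19 2-[4-(acetyloxy)-3-methoxyphenyl]-7-hydroxy-8-methoxy-4-oxo-4H-chromene-3,5-diyl diacetate
Conditions: PhSH (1.2 equiv), imidazole (cat.), NMP, 0 °C
Reagents that add atoms: none
Why: Chemoselective acyl transfer to thiophenolate should take the O7 acetate, the most electrophilic one because the 7-phenoxide, para-conjugated with the C4 carbonyl, is the best leaving group.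

Step 15
Reactants: 19 7-hydroxy triacetate
Product: 20 2-[4-(acetyloxy)-3-methoxyphenyl]-8-methoxy-7-[(3-methylbut-2-en-1-yl)oxy]-4-oxo-4H-chromene-3,5-diyl diacetate
Conditions: prenyl bromide (1.2 equiv), K2CO3, DMF, rt
Reagents that add atoms: 1-bromo-3-methylbut-2-ene, CC(C)=CCBr
Why: Williamson etherification (SN2 at the primary allylic bromide) of the acidic 7-OH under mild carbonate conditions that should leave the three acetates in place.

Step 16
Reactants: 20 7-O-prenyl triacetate
Product: 21 3,5-dihydroxy-2-(4-hydroxy-3-methoxyphenyl)-8-methoxy-7-[(3-methylbut-2-en-1-yl)oxy]-4H-chromen-4-one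
Conditions: NH3 (7 M in MeOH), 0 °C to rt, argon
Reagents that add atoms: none
Why: Ammonolysis cleaves the three aryl acetates, and the prenyl aryl ether and the methyl ethers are inert to ammonia in methanol.

**Compound list**

1 | 2,4,6-trihydroxybenzaldehyde | O=Cc1c(O)cc(O)cc1O | starting material
2 | 2,4-bis(benzyloxy)-6-hydroxybenzaldehyde | O=Cc1c(O)cc(OCc2ccccc2)cc1OCc1ccccc1 | intermediate
3 | 2,4-bis(benzyloxy)-6-(methoxymethoxy)benzaldehyde | O=Cc1c(OCOC)cc(OCc2ccccc2)cc1OCc1ccccc1 | intermediate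
4 | 2,4-bis(benzyloxy)-6-(methoxymethoxy)phenyl formate | O=COc1c(OCOC)cc(OCc2ccccc2)cc1OCc1ccccc1 | intermediate (not isolated)
5 | 2,4-bis(benzyloxy)-6-(methoxymethoxy)phenol | Oc1c(OCOC)cc(OCc2ccccc2)cc1OCc1ccccc1 | intermediate
6 | 1,5-bis(benzyloxy)-2-methoxy-3-(methoxymethoxy)benzene | COc1c(OCOC)cc(OCc2ccccc2)cc1OCc1ccccc1 | intermediate
7 | 3,5-bis(benzyloxy)-2-methoxyphenol | COc1c(O)cc(OCc2ccccc2)cc1OCc1ccccc1 | intermediate
8 | 4-(benzyloxy)-3-methoxybenzoic acid | COc1cc(C(=O)O)ccc1OCc1ccccc1 | starting material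
9 | 4-(benzyloxy)-3-methoxybenzoyl chloride | COc1cc(C(=O)Cl)ccc1OCc1ccccc1 | intermediate
10 | ethyl 2-(benzyloxy)acetate | CCOC(=O)COCc1ccccc1 | starting material
11 | ethyl 2-(benzyloxy)-3-[4-(benzyloxy)-3-methoxyphenyl]-3-oxopropanoate (racemic) | CCOC(=O)C(OCc1ccccc1)C(=O)c1ccc(OCc2ccccc2)c(OC)c1 | intermediate
12 | ethyl (2E)-2-(benzyloxy)-3-[4-(benzyloxy)-3-methoxyphenyl]-3-{[(4-methylphenyl)sulfonyl]oxy}prop-2-enoate (tosyloxy cis to ester) | CCOC(=O)/C(OCc1ccccc1)=C(\OS(=O)(=O)c1ccc(C)cc1)c1ccc(OCc2ccccc2)c(OC)c1 | intermediate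
13 | ethyl (2E)-2-(benzyloxy)-3-[4-(benzyloxy)-3-methoxyphenyl]-3-[3,5-bis(benzyloxy)-2-methoxyphenoxy]prop-2-enoate (aryloxy cis to ester) | CCOC(=O)/C(OCc1ccccc1)=C(\Oc1cc(OCc2ccccc2)cc(OCc2ccccc2)c1OC)c1ccc(OCc2ccccc2)c(OC)c1 | intermediate
14 | (2E)-2-(benzyloxy)-3-[4-(benzyloxy)-3-methoxyphenyl]-3-[3,5-bis(benzyloxy)-2-methoxyphenoxy]prop-2-enoic acid (aryloxy cis to carboxyl) | OC(=O)/C(OCc1ccccc1)=C(\Oc1cc(OCc2ccccc2)cc(OCc2ccccc2)c1OC)c1ccc(OCc2ccccc2)c(OC)c1 | intermediate
15 | mixed anhydride of 14 with trifluoroacetic acid | O=C(OC(=O)C(F)(F)F)/C(OCc1ccccc1)=C(\Oc1cc(OCc2ccccc2)cc(OCc2ccccc2)c1OC)c1ccc(OCc2ccccc2)c(OC)c1 | intermediate (not isolated)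
16 | 3,5,7-tris(benzyloxy)-2-[4-(benzyloxy)-3-methoxyphenyl]-8-methoxy-4H-chromen-4-one | O=c1c(OCc2ccccc2)c(-c2ccc(OCc3ccccc3)c(OC)c2)oc2c(OC)c(OCc3ccccc3)cc(OCc3ccccc3)c12 | intermediate
17 | 3,5,7-trihydroxy-2-(4-hydroxy-3-methoxyphenyl)-8-methoxy-4H-chromen-4-one (limocitrin) | COc1cc(-c2oc3c(OC)c(O)cc(O)c3c(=O)c2O)ccc1O | intermediate
18 | 2-[4-(acetyloxy)-3-methoxyphenyl]-8-methoxy-4-oxo-4H-chromene-3,5,7-triyl triacetate | COc1cc(-c2oc3c(OC)c(OC(C)=O)cc(OC(C)=O)c3c(=O)c2OC(C)=O)ccc1OC(C)=O | intermediate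
19 | 2-[4-(acetyloxy)-3-methoxyphenyl]-7-hydroxy-8-methoxy-4-oxo-4H-chromene-3,5-diyl diacetate | COc1cc(-c2oc3c(OC)c(O)cc(OC(C)=O)c3c(=O)c2OC(C)=O)ccc1OC(C)=O | intermediate
20 | 2-[4-(acetyloxy)-3-methoxyphenyl]-8-methoxy-7-[(3-methylbut-2-en-1-yl)oxy]-4-oxo-4H-chromene-3,5-diyl diacetate | COc1cc(-c2oc3c(OC)c(OCC=C(C)C)cc(OC(C)=O)c3c(=O)c2OC(C)=O)ccc1OC(C)=O | intermediate
21 | 3,5-dihydroxy-2-(4-hydroxy-3-methoxyphenyl)-8-methoxy-7-[(3-methylbut-2-en-1-yl)oxy]-4H-chromen-4-one | COc1cc(-c2oc3c(OC)c(OCC=C(C)C)cc(O)c3c(=O)c2O)ccc1O | target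

**Step count**

Total steps: 16. Longest linear sequence: 13 (steps 1–5, then 9–16).

**Steps most likely to fail**

Step 9. The phenoxide may attack sulfur (sulfonyl transfer, returning the keto ester) or fail to add at the crowded β-carbon, which is deactivated by the α-benzyloxy donor. The fallback sets out from phenol 7 and comes back at 16: the aryl vinyl ether is made by conjugate addition to an alkyne, and the C3 oxygen is added after ring closure.
- Purchased 4-(benzyloxy)-3-methoxybenzaldehyde would be homologated by the Corey–Fuchs sequence (CBr4, PPh3; then n-BuLi and ethyl chloroformate) through 1-(benzyloxy)-4-(2,2-dibromoethenyl)-2-methoxybenzene F1 to ethyl 3-[4-(benzyloxy)-3-methoxyphenyl]prop-2-ynoate F2.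
- Phenol 7 with K2CO3 in DMF should add to F2 to give ethyl (2Z)-3-[4-(benzyloxy)-3-methoxyphenyl]-3-[3,5-bis(benzyloxy)-2-methoxyphenoxy]prop-2-enoate F3, and LiOH would give (2Z)-3-[4-(benzyloxy)-3-methoxyphenyl]-3-[3,5-bis(benzyloxy)-2-methoxyphenoxy]prop-2-enoic acid F4.
- (CF3CO)2O would close the same C4–C4a bond to give 5,7-bis(benzyloxy)-2-[4-(benzyloxy)-3-methoxyphenyl]-8-methoxy-4H-chromen-4-one F5.
- Lithiation at C3 with LiN(i-Pr)2 at −78 °C, B(OMe)3 and oxidation with H2O2/AcOH would give 5,7-bis(benzyloxy)-2-[4-(benzyloxy)-3-methoxyphenyl]-3-hydroxy-8-methoxy-4H-chromen-4-one F6, and BnBr/K2CO3 returns to 16.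

Step 11. The very electron-rich ring A may be C-trifluoroacetylated, or the acid set free may degrade the enol ether before ring closure. Partial loss of the O5 benzyl group would be harmless, since step 12 removes all four. The fallback sets out from acid 14 and comes back at 16: the electrophile becomes an iminium triflate under buffered, non-acidic conditions (Vilsmeier-type closure of the same bond).
- Acid 14 would be coupled with dimethylamine (EDC·HCl, HOBt) to (2E)-2-(benzyloxy)-3-[4-(benzyloxy)-3-methoxyphenyl]-3-[3,5-bis(benzyloxy)-2-methoxyphenoxy]-N,N-dimethylprop-2-enamide F7.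
- Tf2O and 2-chloropyridine in CH2Cl2 at −78 to 0 °C should activate the amide, and attack by C4a would give N-{3,5,7-tris(benzyloxy)-2-[4-(benzyloxy)-3-methoxyphenyl]-8-methoxy-4H-chromen-4-ylidene}-N-methylmethanaminium trifluoromethanesulfonate F8.
- Aqueous NaHCO3 would hydrolyse F8 to 16.

Step 14. Acetyl transfer may not be site-selective: the flanking 8-methoxy group may slow attack at the O7 acetate so that the O4′ or O3 acetate is cleaved alongside it. The fallback sets out from limocitrin 17 and comes back at 21, without acyl differentiation. An acidity-controlled Mitsunobu etherification with 3-methylbut-2-en-1-ol, PPh3 and DIAD (one equivalent each, THF, 0 °C) should alkylate the 7-OH first, because it is the most acidic hydroxyl and the 3-OH and 5-OH are hydrogen-bonded to the C4 carbonyl.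

**Further compounds**

F1 | step 9 | 1-(benzyloxy)-4-(2,2-dibromoethenyl)-2-methoxybenzene | COc1cc(C=C(Br)Br)ccc1OCc1ccccc1
F2 | step 9 | ethyl 3-[4-(benzyloxy)-3-methoxyphenyl]prop-2-ynoate | CCOC(=O)C#Cc1ccc(OCc2ccccc2)c(OC)c1
F3 | step 9 | ethyl (2Z)-3-[4-(benzyloxy)-3-methoxyphenyl]-3-[3,5-bis(benzyloxy)-2-methoxyphenoxy]prop-2-enoate | CCOC(=O)/C=C(\Oc1cc(OCc2ccccc2)cc(OCc2ccccc2)c1OC)c1ccc(OCc2ccccc2)c(OC)c1
F4 | step 9 | (2Z)-3-[4-(benzyloxy)-3-methoxyphenyl]-3-[3,5-bis(benzyloxy)-2-methoxyphenoxy]prop-2-enoic acid | OC(=O)/C=C(\Oc1cc(OCc2ccccc2)cc(OCc2ccccc2)c1OC)c1ccc(OCc2ccccc2)c(OC)c1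
F5 | step 9 | 5,7-bis(benzyloxy)-2-[4-(benzyloxy)-3-methoxyphenyl]-8-methoxy-4H-chromen-4-one | O=c1cc(-c2ccc(OCc3ccccc3)c(OC)c2)oc2c(OC)c(OCc3ccccc3)cc(OCc3ccccc3)c12
F6 | step 9 | 5,7-bis(benzyloxy)-2-[4-(benzyloxy)-3-methoxyphenyl]-3-hydroxy-8-methoxy-4H-chromen-4-one | O=c1c(O)c(-c2ccc(OCc3ccccc3)c(OC)c2)oc2c(OC)c(OCc3ccccc3)cc(OCc3ccccc3)c12
F7 | step 11 | (2E)-2-(benzyloxy)-3-[4-(benzyloxy)-3-methoxyphenyl]-3-[3,5-bis(benzyloxy)-2-methoxyphenoxy]-N,N-dimethylprop-2-enamide | CN(C)C(=O)/C(OCc1ccccc1)=C(\Oc1cc(OCc2ccccc2)cc(OCc2ccccc2)c1OC)c1ccc(OCc2ccccc2)c(OC)c1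
F8 | step 11 | N-{3,5,7-tris(benzyloxy)-2-[4-(benzyloxy)-3-methoxyphenyl]-8-methoxy-4H-chromen-4-ylidene}-N-methylmethanaminium trifluoromethanesulfonate | C[N+](C)=C1C(OCc2ccccc2)=C(c2ccc(OCc3ccccc3)c(OC)c2)Oc2c(OC)c(OCc3ccccc3)cc(OCc3ccccc3)c21.[O-]S(=O)(=O)C(F)(F)F
F0 | step 14 | none | none
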